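1. A rate in proportion to the Kat charged is hard to square with the two earlier runs. At 3.00 min north-east holds 1.69 times the Pdt of north, larger than their Kat ratio of 1.57, though each reading scatters by 0.3 percentage points.

common to all: Sub 0.069 M; Rgt 0.0725 M; Spx 0.11 mM; Rgt2 1.2 mM

| charge | Kat | remark |
|---|---|---|
| north | 0.49 mM | run made earlier |
| north-east | 0.77 mM | run made earlier |
| flask | 0.35 mM |  |

| run | time / min | Pdt / % | Sub / % |
|---|---|---|---|
| north | 0.667 | 1.7 | 62.8 |
| north | 2.00 | 5.6 | 59.6 |
| north | 3.00 | 8.3 | 58.2 |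
| north | 5.00 | 13.8 | 55.2 |
| north | 8.00 | 20.4 | 50.1 |
| north-east | 1.33 | 7.0 | 59.3 |
| north-east | 3.00 | 14.0 | 54.1 |
| north-east | 4.00 | 18.2 | 51.1 |
| north-east | 6.00 | 25.6 | 47.3 |
| north-east | 8.00 | 31.7 | 43.4 |

(readings scatter by 0.3 percentage points)

- apparent order in Rgt when 50% of the Sub are converted (percent change of the rate of making Pdt for one percent more Rgt charged)
- apparent order in Kat when 50% of the Sub are converted (percent change of the rate of making Pdt for one percent more Kat charged)

- the analysis behind the earlier runs scatters by 0.3 percentage points, standard deviation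
- steps that have been proposed: Sub + Kat <-> Kat + Imd; Rgt + Kat + Imd -> Kat + Pdt; Kat + Spx -> Kat.Spx; Kat + Rgt2 <-> Kat.Rgt2
- no earlier run changes the charge of Rgt; that part of a forecast is a guess

2. First rung: Kat turns Sub into Imd. By 0.667 min north's Sub is down to 62.8% with Pdt at 1.7%. [Imd]/[Sub] reads 0.565 there and 0.589 at 8.00 min, so I treat this step as an equilibrium.

3. An inference from the runs, not a reading: Spx takes Kat away as Kat.Spx. Its charge is smaller than the Kat charge, so I subtract 0.11 mM from Kat in each run. The remainders stand in the ratio 1.74, nearer to the reading than the plain Kat ratio.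

4. Slower rung, the rate-limiting step: Kat turns Imd and Rgt into Pdt. North needs 8.00 min, longer than the first rung, to reach 20.4%. I take the rate as following remaining Kat, [Imd] and [Rgt].

5. If a fixed amount comes off a charge and the rate is in proportion to the remainder, the percent change of the rate for one percent more charge is the lever, the charge over the remainder. For Kat in the flask, the lever is 1.46.

6. I apply the same rule to Rgt. North reaches Sub 50.1% with Pdt 20.4%, and I assume the flask matches, so 14.1 mM comes off Rgt. My lever is 1.24, a guess, since no earlier run changes the Rgt charge.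

7. The forecast gives 1.24 (1 to 1.35) for Rgt and 1.45 (1.2 to 1.7) for Kat, on these grounds: “Spx therefore poisons stoichiometrically”.

The flask gives 1.2 for Rgt and 1.5 for Kat.

    Sub + Kat ⇌ Kat + Imd (K = 0.580, k = 215 M⁻¹ s⁻¹)
    Rgt + Kat + Imd → Kat + Pdt (k = 74.6 M⁻² s⁻¹)
    Kat + Spx → Kat.Spx (k = 11000 M⁻¹ s⁻¹)
    Kat + Rgt2 ⇌ Kat.Rgt2, settled at all times (K = 350 M⁻¹)

By 0.600 min the flask's Spx stands at 0%, and at 3.00 min its catalyst is Kat.Spx 31.4%, Kat 49.1% and Kat.Rgt2 19.5%. Dividing the flask's charge by its lever gives 0.240 mM of catalyst not held as Kat.Spx, Kat and Kat.Rgt2 counted together, against 0.380 mM in north. Scaling north's 8.3% of Pdt at 3.00 min by that ratio gives 5.24%, and the flask holds 5.47% at 3.00 min.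

The runs are calculated with made-up constants.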